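The starting material left over in a flask is not among the readings, yet the target tells how fast it goes.

| flask | starting material | gas phase | remark | time |
|---|---|---|---|---|
| spring | 20 mM | 1.5 mM (held) | the very flask that is asked about, followed so far |  |
| dusk | 10 mM | 1.5 mM (held) | run made earlier |  |
| flask | 20 mM | 1.5 mM (held) |  | 3.0 h |

spring run (percent of the starting material charged)

| time / min | target / % | idle adduct / % |
|---|---|---|
| 2.00 | 1.0 | 1.1 |
| 6.00 | 1.9 | 0 |
| 12.0 | 2.1 | 2.8 |
| 20.0 | 3.6 | 1.4 |
| 25.0 | 2.9 | 2.1 |
| 30.0 | 3.3 | 1.2 |

dusk run (percent of the starting material charged)

| time / h | target / % | idle adduct / % |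
|---|---|---|
| 0.200 | 1.8 | 2.0 |
| 0.667 | 5.4 | 6.7 |
| 1.00 | 6.8 | 6.1 |
| 1.50 | 7.1 | 8.4 |
| 2.50 | 8.7 | 7.7 |
| 3.00 | 11.2 | 9.3 |

(readings scatter by 1 percentage point)

- how much target and idle adduct together there is at 3.0 h, in percent of the starting material charged
- concentration of dissolved gas in solution at 50 min, in percent of saturation
- the change that raises the amount of target and idle adduct together at 3.0 h, in percent of the starting material charged most ("none" if none brings more than 2 percentage points) (eta / epsilon / none)
- amount of target and idle adduct together at 3.0 h, in percent of the starting material charged, after eta

- what is said of target includes idle adduct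
- at the start none of the gas phase is in solution

- eta: doubling the transfer coefficient of the gas phase, all else as stated
- epsilon: doubling the saturation concentration of gas phase, all else as stated

Spring stays at or below 3.6% of its charge up to 30.0 min, while dusk reads 5.4% of its own at 0.667 h. With dissolved gas held, a first-order loss of starting material leaves percentages equal at both charges; a second-order drain lowers them at the larger charge. With dissolved gas held, target forms pseudo-first-order in c(starting material), and under such a drain target in mM follows the exposure, charge times time, rising late with its logarithm. The readings agree: 20 mM for 30.0 min and 10 mM for 1.00 h are equal exposures, and they hold 0.660 mM and 0.680 mM.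

The flask at 3.0 h has twice the exposure of the last dusk reading, so two dusk readings carry the estimate. One scatter on the last one moves it by 0.82 percentage points, on the 1.00 h one by 0.32 points. Those two give the log gain, target won per e-fold of exposure, 0.401 mM, and my estimate is 6.99%.

Idle adduct beside target reads 2.0% to 1.8% at the first dusk reading and 9.3% to 11.2% at the last, a ratio that does not rise, so, taking the adduct to hold dissolved gas, I read dissolved gas as near saturation by 50 min. Eta should then add little, and epsilon, doubling the target rate, roughly 6.99%.

The forecast says 12% (8.5% to 17%), 75% of saturation and 13.5% after eta, and it picks epsilon as the best change: “Doubling saturation should help most”.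

The flask gives 6.61% and 98.5% of saturation; eta adds 0.29 points, reaching 6.90%, and epsilon adds 5.4 points, so the best change is epsilon.

    gas phase ⇌ dissolved gas, rate k1*(csat - [dissolved gas]) (kL = 0.0104 s⁻¹)
    starting material + dissolved gas → target (k = 0.0396 M⁻¹ s⁻¹)
    starting material → side product (k = 3.26 × 10⁻⁶ s⁻¹)
    2 starting material → self-condensation product (k = 0.0615 M⁻¹ s⁻¹)
    dissolved gas + target ⇌ idle adduct, settled at all times (K = 3200 M⁻¹)

For the neighbour flask charged with 80 mM of starting material, the gain added to this flask's 6.61% gives 2.35%, and that neighbour holds 2.16%. Reckoned for this flask at the full charge with dissolved gas at saturation, the step to self-condensation product uses starting material 41.4 times as fast as the step to target. With 2.51% of the starting material left at 3.00 h, that ratio has fallen to 1.0.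

The readings stem from a simulated flask for an exercise, noise included.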